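**Analysis of the target**

Nigrasin I (21) is a flavone in which ring A (C4a to C8a) is fused to the 4-pyranone ring C and ring B is bonded to C2. Ring A carries hydroxyls at C5 and C7, a hydrogen at C6 and a 2-methylbut-3-en-2-yl ("reverse prenyl") group at C8; C3 carries a 3-methylbut-2-enyl (prenyl) group; ring B is a resorcinol with hydroxyls at C2' and C4' and hydrogens at C3', C5' and C6'. There is no stereocentre and no stereogenic double bond, so every problem is one of regiochemistry and chemoselectivity. The sensitive groups are four phenols (the C5 hydroxyl chelated to the C4 carbonyl), a trisubstituted alkene and a terminal vinyl group that both take up acid and oxidants (the vinyl group lies next to the C7 hydroxyl), and the electron-rich rings A and B, which capture electrophiles. Three things make the synthesis hard: the quaternary benzylic carbon must be set on C8, between O1 and O7, while C6 stays free; the C2–C1' bond is flanked by the C3 prenyl group and the C2' hydroxyl, which makes a late coupling of two hindered halves unattractive; and the last operations must spare both olefins. The plan rests on the oxygen pattern of ring B: oxygen at C2' and C4' with hydrogen at C3', C5' and C6' is what a four-carbon 1,3-dioxygenated diene gives on addition to a terminal alkyne, and C2, the β-carbon of the pyranone enone, is a position at which such an alkyne is polarised.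

**Retrosynthetic reasoning**

21 from 20. The last disconnection removes the two methoxymethyl ethers on O5 and O7. Acetal ethers are chosen for ring A because they survive the strong bases, the hydride and the heat of the sequence and come off with dilute acid. The forward step must free two phenols without touching the prenyl and vinyl groups or the resorcinol ring.

20 from 15 and 18. Ring B is cut at C1'–C2' and C5'–C6'. This removes the whole resorcinol ring as the four-carbon diene 18 and leaves a two-carbon ethynyl group on C2 (15). Cutting here and not at C2–C1' means the congested bond between rings C and B already exists as the C2–alkyne bond before ring B is made, and no ortho-substituted aryl metal or halide is needed. The forward reaction must be a regioselective [4+2] addition of 18 to the alkyne, followed by aromatisation with loss of the methoxy group.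

15 from 12 by way of 14 and 13. The alkyne is traced to aldehyde 14 by a one-carbon homologation, 14 to carbinol 13 and 13 to ester 12. The detour through the ester is deliberate. A C2 substituent introduced at the aldehyde oxidation level would have to be masked as an acetal, and its unmasking would need stronger acid than the ring A ethers tolerate. The ester is reduced and re-oxidised under neutral conditions.

12 from 7 and 8. Ring C is cut at C2–C3 and O1–C2. A crossed Claisen condensation of ketone 7 with oxalate 8 makes C2–C3. The keto carbonyl so formed is electrophilic enough to be trapped by the neighbouring phenol as hemiketal 10, so O1–C2 forms on neutralisation and the final elimination can be done with base and not acid. Only the oxygen that becomes O1 is free in 7, so the ring can close in one direction only.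

7 from 6 and 2. The C3–CH2 bond is cut. The prenyl group is put on the α-carbon of the aryl ketone before ring C exists, because a chromone cannot be alkylated at C3 directly; the forward step is a single alkylation of a phenoxide–enolate dianion.

6 from 4 by way of 5. The bond from C8 to the quaternary carbon is traced to an aryl prenyl ether: a [3,3] shift from oxygen to the ortho carbon inverts the allyl unit and turns the prenyl group of 2 into the reverse prenyl group. The ether is placed on the oxygen para to the acetyl group (the future O7), not on the ortho oxygen (the future O1). From the ortho oxygen the para carbon (the future C6) would be open, and a second [3,3] shift of the dienone would carry the group there as a normal prenyl unit. In 4 the para carbon bears the acetyl group, so only the two ortho carbons are available, and the free, chelated hydroxyl directs the shift to the carbon between it and the ether oxygen. Capping the new phenol then gives 6, in which only the hindered, chelated hydroxyl is free.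

4 from 1 and 2 by way of 3. The prenyl ether is made at the only non-chelated hydroxyl of 1. One methoxymethyl group is then placed on one of the two equivalent chelated hydroxyls; the other stays locked in the hydrogen bond, which breaks the symmetry without a selectivity problem.

18 from 16 by way of 17. The diene is the bis-silyl dienol ether of acetoacetate 16, made by silylating first the ketone enol (17) and then the ester dienolate.

**Alternatives that were turned down**

Alternative 1: The quaternary carbon of the C8 side chain is disconnected at its C–CH3 and C–vinyl bonds and traced to the carbonyl carbon of an aryl methyl ketone, carbonate A1.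
- Forward key step: a methyl Grignard reagent adds to the ketone of A1, the carbonate migrates to the new alkoxide and leaves, and the resulting quinone methide A2 takes up a vinyl Grignard reagent at its exocyclic carbon to give phenol A3. No ring is closed.
- For it: the reverse prenyl group is placed with no regiochemical question, in one flask at low temperature and with no sigmatropic competition. On this point it is stronger than step 3 of the chosen route, which relies on chelation control at 190 °C.
- Against it: the step consumes the only acyl carbon of ring A. In A3 the carbon that must become C4a is a CH between a hydroxyl and a methoxymethyl ether, so the ring C ketone has to be brought back by ortho acylation of a hindered, acid-sensitive phenol, with the carbon between the two ethers competing. Rings C and B, including the crowded C2–C1' bond, are all still to be built.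
- Comparison: the alternative solves the side chain and nothing of the flavone core. The chosen route keeps the acetyl carbon of 1 as C4 and uses its key step to make ring B, at the cost of a less certain Claisen step.

Alternative 2: The C2–C1' bond and the C3–CH2 bond are both cut, leading to chromone A4 (unsubstituted at C2 and C3), aryl Grignard reagent A5 and prenyl bromide 2.
- Forward key step: copper-catalysed conjugate addition of A5 to A4, then C-alkylation of the enolate with 2, gives the trans-flavanone A6. No ring is closed.
- For it: two carbon–carbon bonds are made in one flask, ring B comes ready-made from a cheap resorcinol, and A4 is one formylation–cyclisation step from acetophenone 6. In convergence and step count it is stronger than the chosen route, which needs ten steps to reach alkyne 15.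
- Against it: the product is at the flavanone oxidation level. Dehydrogenating a 3-alkylated flavanone needs quinone, halogen, selenium or palladium oxidants, which also attack the allylic positions of both side chains and the electron-rich rings. The two stereocentres that the step sets are discarded. Conjugate addition of an ortho-substituted aryl nucleophile to an electron-rich 5,7-dialkoxychromone is slow, and magnesium enolates alkylate sluggishly, with O-alkylation and double alkylation as competitors.
- Comparison: the chosen strategy reaches the flavone oxidation level directly, never oxidises in the presence of the side chains, and forms the crowded C2–aryl connection by building a ring onto it and not by joining two hindered partners.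

Alternative 3: Ring A is disconnected at C5–C6, C7–C8 and C4a–C5, leading to the pyranonyl diazo ketone A7 (rings C and B complete) and the siloxyalkyne A8.
- Forward key step: irradiation of A7 causes Wolff rearrangement to a vinylketene, which adds A8 in a [2+2] sense; four-electron opening of the cyclobutenone and six-electron electrocyclisation close ring A, and tautomerisation gives phenol A9.
- For it: the fully substituted ring A is made in one operation, with O5 free and O7 silylated and the C8 side chain carried in on the diazo carbon. This needs no Claisen rearrangement and no protecting-group sequence on ring A, so here it is stronger than the chosen route.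
- Against it: A7 is a tetrasubstituted pyranone that already carries ring B (so the crowded C2–aryl bond is moved, not avoided), the prenyl group and a diazo ketone whose diazo carbon sits next to a quaternary carbon. Its preparation would take at least as many steps as alkyne 15. Under irradiation the pyranone chromophore, the vinyl group beside the carbene or ketene centre and the prenyl alkene offer competing paths (cyclopropanation, 1,2-shift, intramolecular [2+2]).
- Comparison: both strategies close a benzene ring late. The chosen one does it as a thermal ground-state reaction on a stable terminal alkyne made from commercial phloroacetophenone, and gives up the one-step differentiation of O5 and O7.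

Key step: step 13

**Remarks on the chemistry**

- Compounds 9, 10, 11 and 19 are racemic, and 10 and 11 are diastereomer mixtures. Their stereocentres vanish in the following operation, so their SMILES carry no stereo labels.
- Diene 18 is written as the (1Z) isomer. The geometry at C1 has no consequence, because C1 becomes an aromatic carbon.

**Route**

Step 1
Reactants: 1 2,4,6-trihydroxyacetophenone; 2 prenyl bromide (1-bromo-3-methylbut-2-ene)
Product: 3 1-[2,6-dihydroxy-4-(3-methylbut-2-enyloxy)phenyl]ethanone
Conditions: 2 (1.0 equiv), K2CO3 (1.1 equiv), acetone, reflux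
Reagents that add atoms: none
Why: Williamson etherification; the C4 hydroxyl, para to the acetyl group, is the most acidic and the only one not tied up in a hydrogen bond to the carbonyl, so one equivalent of the allylic bromide should alkylate it in preference to the two chelated hydroxyls.

Step 2
Reactants: 3 1-[2,6-dihydroxy-4-(3-methylbut-2-enyloxy)phenyl]ethanone
Product: 4 1-[2-hydroxy-6-(methoxymethoxy)-4-(3-methylbut-2-enyloxy)phenyl]ethanone
Conditions: MOMCl (1.2 equiv), i-Pr2NEt, CH2Cl2, 0 °C → rt
Reagents that add atoms: chloromethyl methyl ether, COCCl
Why: O-Alkylation of a phenol with an α-chloro ether; the two hydroxyls of 3 are equivalent, and once one is capped the other is held by the carbonyl in a strong hydrogen bond and resists a second alkylation, as in the usual partial protection of phloroacetophenones.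

Step 3
Reactants: 4 1-[2-hydroxy-6-(methoxymethoxy)-4-(3-methylbut-2-enyloxy)phenyl]ethanone
Product: 5 1-[2,4-dihydroxy-6-(methoxymethoxy)-3-(2-methylbut-3-en-2-yl)phenyl]ethanone
Conditions: PhNEt2, 190 °C, argon, sealed tube, short reaction time
Reagents that add atoms: none
Why: Aromatic Claisen rearrangement: the [3,3] shift moves the allyl unit from O4 to an ortho carbon with inversion, so the prenyl ether becomes the 2-methylbut-3-en-2-yl group; the para carbon carries the acetyl group, which excludes a following Cope shift, and of the two ortho carbons C3 should be favoured because the dienone formed there keeps the hydrogen-bonded enol–ketone conjugation C2(OH)=C1–C=O, the chelation control known for 4-allyloxy-2-hydroxyaryl ketones; enolisation restores the arene.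

Step 4
Reactants: 5 1-[2,4-dihydroxy-6-(methoxymethoxy)-3-(2-methylbut-3-en-2-yl)phenyl]ethanone
Product: 6 1-[2-hydroxy-4,6-bis(methoxymethoxy)-3-(2-methylbut-3-en-2-yl)phenyl]ethanone
Conditions: MOMCl (1.2 equiv), i-Pr2NEt, CH2Cl2, 0 °C → rt
Reagents that add atoms: chloromethyl methyl ether, COCCl
Why: O-Alkylation of the non-chelated C4 phenol; the C2 hydroxyl is both hydrogen-bonded to the carbonyl and shielded by the tertiary alkyl group, so it should stay free for the later ring closure.

Step 5
Reactants: 6 1-[2-hydroxy-4,6-bis(methoxymethoxy)-3-(2-methylbut-3-en-2-yl)phenyl]ethanone; 2 prenyl bromide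
Product: 7 1-[2-hydroxy-4,6-bis(methoxymethoxy)-3-(2-methylbut-3-en-2-yl)phenyl]-5-methylhex-4-en-1-one
Conditions: LiN(i-Pr)2 (2.2 equiv), THF, −78 → 0 °C; then 2 (1.05 equiv), −78 → 0 °C; AcOH quench
Reagents that add atoms: none
Why: Enolate alkylation: two equivalents of amide base give the phenoxide–enolate dianion, whose carbon terminus is far more nucleophilic than the hindered, lithium-chelated phenoxide oxygen, and the primary allylic bromide reacts by SN2; one equivalent of 2 at low temperature limits double alkylation.

Step 6
Reactants: 7 1-[2-hydroxy-4,6-bis(methoxymethoxy)-3-(2-methylbut-3-en-2-yl)phenyl]-5-methylhex-4-en-1-one; 8 diethyl oxalate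
Product: 10 ethyl 2-hydroxy-5,7-bis(methoxymethoxy)-8-(2-methylbut-3-en-2-yl)-3-(3-methylbut-2-enyl)-4-oxochromane-2-carboxylate (diastereomer mixture), via open-chain diketo ester 9 (not isolated)
Conditions: LiN(SiMe3)2 (3.3 equiv), THF, −78 °C; 8 (1.5 equiv), −78 °C → rt; AcOH quench
Reagents that add atoms: none
Why: Crossed Claisen condensation of a ketone enolate with the non-enolisable, doubly activated oxalate, the classical entry to chromone-2-carboxylates that also works for α-substituted ortho-hydroxyaryl ketones; on neutralisation the phenol adds to the keto ester carbonyl of 9 and the product is expected to rest as the cyclic hemiketal 10.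

Step 7
Reactants: 10 ethyl 2-hydroxy-5,7-bis(methoxymethoxy)-8-(2-methylbut-3-en-2-yl)-3-(3-methylbut-2-enyl)-4-oxochromane-2-carboxylate
Product: 12 ethyl 5,7-bis(methoxymethoxy)-8-(2-methylbut-3-en-2-yl)-3-(3-methylbut-2-enyl)-4-oxo-4H-chromene-2-carboxylate, via hemiketal mesylate 11 (not isolated)
Conditions: MsCl (1.5 equiv), Et3N (4 equiv), CH2Cl2, 0 °C → rt
Reagents that add atoms: none
Why: Dehydration of a β-hydroxy ketone by sulfonylation and E1cB elimination: the hemiketal hydroxyl is mesylated and the C4 enolate expels methanesulfonate to give the pyranone; no acid is used, so both methoxymethyl ethers stay and O1 remains on the phenol on which it was set.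

Step 8
Reactants: 12 ethyl 5,7-bis(methoxymethoxy)-8-(2-methylbut-3-en-2-yl)-3-(3-methylbut-2-enyl)-4-oxo-4H-chromene-2-carboxylate
Product: 13 2-(hydroxymethyl)-5,7-bis(methoxymethoxy)-8-(2-methylbut-3-en-2-yl)-3-(3-methylbut-2-enyl)-4H-chromen-4-one
Conditions: NaBH4, MeOH–THF, 0 °C
Reagents that add atoms: none
Why: Borohydride reduction of an activated ester: the ester on C2 of a chromone is flanked by the ring oxygen and conjugated with the carbonyl and is reduced to the carbinol by NaBH4, while the C4 carbonyl is a vinylogous ester and C2=C3 is tetrasubstituted and donor-substituted, so 1,2- and 1,4-reduction of ring C should not compete.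

Step 9
Reactants: 13 2-(hydroxymethyl)-5,7-bis(methoxymethoxy)-8-(2-methylbut-3-en-2-yl)-3-(3-methylbut-2-enyl)-4H-chromen-4-one
Product: 14 5,7-bis(methoxymethoxy)-8-(2-methylbut-3-en-2-yl)-3-(3-methylbut-2-enyl)-4-oxo-4H-chromene-2-carbaldehyde
Conditions: Dess–Martin periodinane, CH2Cl2, 0 °C → rt
Reagents that add atoms: none
Why: Dess–Martin oxidation of a primary allylic-type alcohol to the aldehyde; the reagent does not touch the trisubstituted and terminal alkenes or the acetal ethers, and the aldehyde cannot over-oxidise under anhydrous conditions.

Step 10
Reactants: 14 5,7-bis(methoxymethoxy)-8-(2-methylbut-3-en-2-yl)-3-(3-methylbut-2-enyl)-4-oxo-4H-chromene-2-carbaldehyde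
Product: 15 2-ethynyl-5,7-bis(methoxymethoxy)-8-(2-methylbut-3-en-2-yl)-3-(3-methylbut-2-enyl)-4H-chromen-4-one
Conditions: dimethyl (1-diazo-2-oxopropyl)phosphonate, K2CO3, MeOH, 0 °C → rt
Reagents that add atoms: dimethyl (1-diazo-2-oxopropyl)phosphonate, CC(=O)C(=[N+]=[N-])P(=O)(OC)OC
Why: Ohira–Bestmann variant of the Seyferth–Gilbert homologation: methanolysis of the reagent gives the diazomethylphosphonate anion, olefination of the aldehyde gives a diazoalkene, and loss of nitrogen with 1,2-hydrogen shift gives the terminal alkyne; the aldehyde is non-enolisable and highly electrophilic, so the reaction should be fast at low temperature.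

Step 11
Reactants: 16 methyl acetoacetate
Product: 17 methyl 3-(trimethylsilyloxy)but-2-enoate
Conditions: Me3SiCl, Et3N, hexane, rt
Reagents that add atoms: chlorotrimethylsilane, C[Si](C)(C)Cl
Why: O-Silylation of the enol of a β-keto ester under soft enolisation with a tertiary amine, the standard first stage in the preparation of bis(silyloxy)dienes.

Step 12
Reactants: 17 methyl 3-(trimethylsilyloxy)but-2-enoate
Product: 18 (1Z)-1-methoxy-1,3-bis(trimethylsilyloxy)buta-1,3-diene
Conditions: LiN(i-Pr)2, THF, −78 °C; Me3SiCl, −78 °C → rt; distillation
Reagents that add atoms: chlorotrimethylsilane, C[Si](C)(C)Cl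
Why: γ-Deprotonation of the silyl enol ether by the amide base gives the ester dienolate, which is silylated on oxygen to the ketene acetal; this is the established preparation of 1-alkoxy-1,3-bis(silyloxy)dienes.

Step 13
Reactants: 15 2-ethynyl-5,7-bis(methoxymethoxy)-8-(2-methylbut-3-en-2-yl)-3-(3-methylbut-2-enyl)-4H-chromen-4-one; 18 (1Z)-1-methoxy-1,3-bis(trimethylsilyloxy)buta-1,3-diene
Product: 20 2-(2,4-dihydroxyphenyl)-5,7-bis(methoxymethoxy)-8-(2-methylbut-3-en-2-yl)-3-(3-methylbut-2-enyl)-4H-chromen-4-one (nigrasin I 5,7-bis(methoxymethyl) ether), via silyl ketal cycloadduct 19 (not isolated)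
Conditions: 18 (3 equiv), PhMe, 110 °C, sealed tube; then citric acid, THF–H2O, rt
Reagents that add atoms: none
Why: Proposed new method: the ethynyl group of 15 is conjugated through C2=C3 with the C4 carbonyl, which makes its terminal carbon the electrophilic end of a vinylogous ynone, so the electron-rich diene 18 should add in a normal-demand, asynchronous [4+2] cycloaddition in which the nucleophilic CH2 terminus of 18 bonds to the alkyne CH (C5'–C6') and the ketene acetal carbon to the internal alkyne carbon (C1'–C2'); the closest known reaction type is the Diels–Alder addition and aromatisation of 1-alkoxy-1,3-bis(silyloxy)dienes with alkynyl ketones and propiolates, which gives 2,4-dioxygenated aryl ketones and esters, whereas an alkyne activated only through a pyranone ring has not been used. Ring B closes in this one intermolecular [4+2] event, both new bonds of the six-membered ring forming on the same face of the diene; a stepwise course (1,6-addition, then attack of the allenyl enolate on the silyloxycarbenium carbon) would lead to the same ring. Cycloadduct 19 is a cyclohexa-1,4-diene with a mixed methyl silyl ketal at C2' and a silyl enol ether at C4'; aqueous citric acid cleaves both, the methoxy group leaves from C2', and the diketo tautomer enolises to the resorcinol, so no oxidant is needed and the ring A ethers are not touched. No stereocentre survives, since the ketal carbon of 19 becomes aromatic. The step needs regioselectivity, oxygen at C2' and C4' and not at C3' and C5', which the polarisation O4=C4–C3=C2–C≡C–H secures by pairing the most nucleophilic diene terminus with the terminal alkyne carbon. It also needs chemoselectivity, which rests on C2=C3 being tetrasubstituted and donor-substituted and on the prenyl and vinyl alkenes being unactivated toward an electron-rich diene. An excess of 18 in a sealed tube offsets the modest dienophilicity and the thermal lability of the diene.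

Step 14
Reactants: 20 2-(2,4-dihydroxyphenyl)-5,7-bis(methoxymethoxy)-8-(2-methylbut-3-en-2-yl)-3-(3-methylbut-2-enyl)-4H-chromen-4-one
Product: 21 nigrasin I, 2-(2,4-dihydroxyphenyl)-5,7-dihydroxy-8-(2-methylbut-3-en-2-yl)-3-(3-methylbut-2-enyl)-4H-chromen-4-one
Conditions: 3 M aq. HCl, MeOH, 45 °C
Reagents that add atoms: none
Why: Acid-catalysed transacetalisation of aryl methoxymethyl ethers to the solvent; the ether peri to the carbonyl is especially labile, and dilute acid in methanol at moderate temperature is the kind of condition under which prenyl side chains of flavonoids are expected to survive.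

**Compound list**

1 | 2,4,6-trihydroxyacetophenone | CC(=O)c1c(O)cc(O)cc1O | starting material
2 | prenyl bromide (1-bromo-3-methylbut-2-ene) | CC(C)=CCBr | starting material
3 | 1-[2,6-dihydroxy-4-(3-methylbut-2-enyloxy)phenyl]ethanone | CC(=O)c1c(O)cc(OCC=C(C)C)cc1O | intermediate
4 | 1-[2-hydroxy-6-(methoxymethoxy)-4-(3-methylbut-2-enyloxy)phenyl]ethanone | CC(=O)c1c(O)cc(OCC=C(C)C)cc1OCOC | intermediate
5 | 1-[2,4-dihydroxy-6-(methoxymethoxy)-3-(2-methylbut-3-en-2-yl)phenyl]ethanone | CC(=O)c1c(O)c(C(C)(C)C=C)c(O)cc1OCOC | intermediate
6 | 1-[2-hydroxy-4,6-bis(methoxymethoxy)-3-(2-methylbut-3-en-2-yl)phenyl]ethanone | CC(=O)c1c(O)c(C(C)(C)C=C)c(OCOC)cc1OCOC | intermediate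
7 | 1-[2-hydroxy-4,6-bis(methoxymethoxy)-3-(2-methylbut-3-en-2-yl)phenyl]-5-methylhex-4-en-1-one | CC(C)=CCCC(=O)c1c(O)c(C(C)(C)C=C)c(OCOC)cc1OCOC | intermediate
8 | diethyl oxalate | CCOC(=O)C(=O)OCC | starting material
9 | ethyl 3-[2-hydroxy-4,6-bis(methoxymethoxy)-3-(2-methylbut-3-en-2-yl)benzoyl]-6-methyl-2-oxohept-5-enoate (racemic) | CCOC(=O)C(=O)C(CC=C(C)C)C(=O)c1c(O)c(C(C)(C)C=C)c(OCOC)cc1OCOC | intermediate (not isolated)
10 | ethyl 2-hydroxy-5,7-bis(methoxymethoxy)-8-(2-methylbut-3-en-2-yl)-3-(3-methylbut-2-enyl)-4-oxochromane-2-carboxylate (racemic diastereomer mixture) | CCOC(=O)C1(O)Oc2c(C(C)(C)C=C)c(OCOC)cc(OCOC)c2C(=O)C1CC=C(C)C | intermediate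
11 | ethyl 2-(methanesulfonyloxy)-5,7-bis(methoxymethoxy)-8-(2-methylbut-3-en-2-yl)-3-(3-methylbut-2-enyl)-4-oxochromane-2-carboxylate (racemic diastereomer mixture) | CCOC(=O)C1(OS(C)(=O)=O)Oc2c(C(C)(C)C=C)c(OCOC)cc(OCOC)c2C(=O)C1CC=C(C)C | intermediate (not isolated)
12 | ethyl 5,7-bis(methoxymethoxy)-8-(2-methylbut-3-en-2-yl)-3-(3-methylbut-2-enyl)-4-oxo-4H-chromene-2-carboxylate | CCOC(=O)c1oc2c(C(C)(C)C=C)c(OCOC)cc(OCOC)c2c(=O)c1CC=C(C)C | intermediate
13 | 2-(hydroxymethyl)-5,7-bis(methoxymethoxy)-8-(2-methylbut-3-en-2-yl)-3-(3-methylbut-2-enyl)-4H-chromen-4-one | OCc1oc2c(C(C)(C)C=C)c(OCOC)cc(OCOC)c2c(=O)c1CC=C(C)C | intermediate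
14 | 5,7-bis(methoxymethoxy)-8-(2-methylbut-3-en-2-yl)-3-(3-methylbut-2-enyl)-4-oxo-4H-chromene-2-carbaldehyde | O=Cc1oc2c(C(C)(C)C=C)c(OCOC)cc(OCOC)c2c(=O)c1CC=C(C)C | intermediate
15 | 2-ethynyl-5,7-bis(methoxymethoxy)-8-(2-methylbut-3-en-2-yl)-3-(3-methylbut-2-enyl)-4H-chromen-4-one | C#Cc1oc2c(C(C)(C)C=C)c(OCOC)cc(OCOC)c2c(=O)c1CC=C(C)C | intermediate
16 | methyl acetoacetate | CC(=O)CC(=O)OC | starting material
17 | methyl 3-(trimethylsilyloxy)but-2-enoate | COC(=O)C=C(C)O[Si](C)(C)C | intermediate
18 | (1Z)-1-methoxy-1,3-bis(trimethylsilyloxy)buta-1,3-diene | C=C(O[Si](C)(C)C)/C=C(/OC)O[Si](C)(C)C | intermediate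
19 | 2-[6-methoxy-4,6-bis(trimethylsilyloxy)cyclohexa-1,4-dien-1-yl]-5,7-bis(methoxymethoxy)-8-(2-methylbut-3-en-2-yl)-3-(3-methylbut-2-enyl)-4H-chromen-4-one (racemic) | COC1(O[Si](C)(C)C)C=C(O[Si](C)(C)C)CC=C1c1oc2c(C(C)(C)C=C)c(OCOC)cc(OCOC)c2c(=O)c1CC=C(C)C | intermediate (not isolated)
20 | 2-(2,4-dihydroxyphenyl)-5,7-bis(methoxymethoxy)-8-(2-methylbut-3-en-2-yl)-3-(3-methylbut-2-enyl)-4H-chromen-4-one | C=CC(C)(C)c1c(OCOC)cc(OCOC)c2c(=O)c(CC=C(C)C)c(-c3ccc(O)cc3O)oc12 | intermediate
21 | nigrasin I | C=CC(C)(C)c1c(O)cc(O)c2c(=O)c(CC=C(C)C)c(-c3ccc(O)cc3O)oc12 | target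

**Step count and least certain steps**

Total: 14 steps. Longest linear sequence: 12 steps (steps 1–10, 13 and 14, from 1 to 21); the diene branch (steps 11 and 12) joins at step 13.

Step 13 (key step, carries the label "Proposed new method:"). The most likely failure is that cycloaddition is too slow: the alkyne is activated only through the pyranone ring, and the two alkoxy groups of ring A feed electron density into the carbonyl, so silyl migration, polymerisation or adventitious hydrolysis of 18 may outrun the addition. Erosion of regiochemistry is a lesser risk, because sterics would prefer to place the bulky ketene acetal end at the terminal carbon, against the electronic preference. The fallback gives up the cycloaddition and builds ring C around a ready-made ring B by known chemistry. It sets out from ketone 7. Heating 7 with 2,4-bis(methoxymethoxy)benzoyl chloride F1 (3 equiv) and DBU in pyridine at about 100 °C should bring about O-aroylation, base-induced acyl transfer to the α-carbon and ring closure with loss of a second aroyl unit as its carboxylate (the base-mediated Baker–Venkataraman/Allan–Robinson sequence for 3-alkylflavones). Because it runs without acid, O1 is fixed on the correct phenol. The product is 2-[2,4-bis(methoxymethoxy)phenyl]-5,7-bis(methoxymethoxy)-8-(2-methylbut-3-en-2-yl)-3-(3-methylbut-2-enyl)-4H-chromen-4-one F2, and methanolysis of its four ethers under the conditions of step 14 comes back to the route at 21.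

Step 3. Two processes may go wrong. The shift may go in part to C5 if chelation control is weaker for the bulky prenyl terminus than for simple allyl groups. Prolonged heating may also let the ortho-(2-methylbut-3-en-2-yl)phenol reorganise further (abnormal Claisen isomerisation of the side chain, ring closure onto a flanking hydroxyl, or loss of the prenyl group). The fallback removes the regiochemical question by symmetry. It sets out from 3, in which both ortho carbons are equivalent and the para carbon is blocked; heating 3 in PhNEt2 should give 1-[2,4,6-trihydroxy-3-(2-methylbut-3-en-2-yl)phenyl]ethanone F3. Treating F3 with MOMCl (2.2 equiv) and i-Pr2NEt should cap the C4 hydroxyl and the unhindered C6 hydroxyl and leave the hydroxyl beside the tertiary alkyl group free, which comes back to the route at 6.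

Step 7. Sulfonylation may take place on the phenol of the ring-opened tautomer of 10 and not on the hemiketal hydroxyl, or the base may trigger retro-Claisen loss of the oxalyl unit, so that ring C does not form. The fallback closes ring C under basic conditions with a different two-carbon unit and sets out from 7. Kostanecki–Robinson acetylation–cyclisation (Ac2O, NaOAc, 160–170 °C) should give 2-methyl-5,7-bis(methoxymethoxy)-8-(2-methylbut-3-en-2-yl)-3-(3-methylbut-2-enyl)-4H-chromen-4-one F4. Condensation of its vinylogously acidic methyl group with N,N-dimethylformamide dimethyl acetal (neat, 130 °C) should give 2-[(E)-2-(dimethylamino)ethenyl]-5,7-bis(methoxymethoxy)-8-(2-methylbut-3-en-2-yl)-3-(3-methylbut-2-enyl)-4H-chromen-4-one F5. Cleavage of the electron-rich enamine double bond with NaIO4 in THF–H2O, which leaves isolated alkenes alone, comes back to the route at aldehyde 14 and replaces steps 6 to 9.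

Step 10. Methoxide may add to the electron-poor alkyne as it forms, or to C2 of the pyranone with ring opening, because the product is a Michael acceptor in basic methanol. The fallback makes the alkyne by olefination and elimination in aprotic media and sets out from 14. A Wittig reaction with the ylide from (bromomethyl)triphenylphosphonium bromide and KOt-Bu in THF at −78 °C should give 2-[(Z)-2-bromoethenyl]-5,7-bis(methoxymethoxy)-8-(2-methylbut-3-en-2-yl)-3-(3-methylbut-2-enyl)-4H-chromen-4-one F6, and dehydrobromination of F6 with Bu4NF in DMF comes back to the route at 15.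

Step 14. The methoxymethyl cations or the formaldehyde set free may be recaptured by the nucleophilic carbons C6, C3' and C5', and the acid may add the C7 hydroxyl or the solvent across the vinyl and prenyl groups. The fallback moves the deprotection ahead of the formation of ring B, so that no resorcinol ring is present when the acetals are cleaved, and sets out from 15. Acidic methanolysis of 15 should give 2-ethynyl-5,7-dihydroxy-8-(2-methylbut-3-en-2-yl)-3-(3-methylbut-2-enyl)-4H-chromen-4-one F7. Silylation in the flask with N,O-bis(trimethylsilyl)acetamide should give 2-ethynyl-8-(2-methylbut-3-en-2-yl)-3-(3-methylbut-2-enyl)-5,7-bis(trimethylsilyloxy)-4H-chromen-4-one F8. Cycloaddition with 18 as in step 13 should then give 2-[6-methoxy-4,6-bis(trimethylsilyloxy)cyclohexa-1,4-dien-1-yl]-8-(2-methylbut-3-en-2-yl)-3-(3-methylbut-2-enyl)-5,7-bis(trimethylsilyloxy)-4H-chromen-4-one F9, and the citric acid work-up, which removes all four silyl groups, comes back to the route at 21.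

**Further compounds**

F1 | step 13 | 2,4-bis(methoxymethoxy)benzoyl chloride | COCOc1ccc(C(=O)Cl)c(OCOC)c1
F2 | step 13 | 2-[2,4-bis(methoxymethoxy)phenyl]-5,7-bis(methoxymethoxy)-8-(2-methylbut-3-en-2-yl)-3-(3-methylbut-2-enyl)-4H-chromen-4-one | C=CC(C)(C)c1c(OCOC)cc(OCOC)c2c(=O)c(CC=C(C)C)c(-c3ccc(OCOC)cc3OCOC)oc12
F3 | step 3 | 1-[2,4,6-trihydroxy-3-(2-methylbut-3-en-2-yl)phenyl]ethanone | CC(=O)c1c(O)cc(O)c(C(C)(C)C=C)c1O
F4 | step 7 | 2-methyl-5,7-bis(methoxymethoxy)-8-(2-methylbut-3-en-2-yl)-3-(3-methylbut-2-enyl)-4H-chromen-4-one | Cc1oc2c(C(C)(C)C=C)c(OCOC)cc(OCOC)c2c(=O)c1CC=C(C)C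
F5 | step 7 | 2-[(E)-2-(dimethylamino)ethenyl]-5,7-bis(methoxymethoxy)-8-(2-methylbut-3-en-2-yl)-3-(3-methylbut-2-enyl)-4H-chromen-4-one | CN(C)/C=C/c1oc2c(C(C)(C)C=C)c(OCOC)cc(OCOC)c2c(=O)c1CC=C(C)C
F6 | step 10 | 2-[(Z)-2-bromoethenyl]-5,7-bis(methoxymethoxy)-8-(2-methylbut-3-en-2-yl)-3-(3-methylbut-2-enyl)-4H-chromen-4-one | Br/C=C\c1oc2c(C(C)(C)C=C)c(OCOC)cc(OCOC)c2c(=O)c1CC=C(C)C
F7 | step 14 | 2-ethynyl-5,7-dihydroxy-8-(2-methylbut-3-en-2-yl)-3-(3-methylbut-2-enyl)-4H-chromen-4-one | C#Cc1oc2c(C(C)(C)C=C)c(O)cc(O)c2c(=O)c1CC=C(C)C
F8 | step 14 | 2-ethynyl-8-(2-methylbut-3-en-2-yl)-3-(3-methylbut-2-enyl)-5,7-bis(trimethylsilyloxy)-4H-chromen-4-one | C#Cc1oc2c(C(C)(C)C=C)c(O[Si](C)(C)C)cc(O[Si](C)(C)C)c2c(=O)c1CC=C(C)C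
F9 | step 14 | 2-[6-methoxy-4,6-bis(trimethylsilyloxy)cyclohexa-1,4-dien-1-yl]-8-(2-methylbut-3-en-2-yl)-3-(3-methylbut-2-enyl)-5,7-bis(trimethylsilyloxy)-4H-chromen-4-one (racemic) | COC1(O[Si](C)(C)C)C=C(O[Si](C)(C)C)CC=C1c1oc2c(C(C)(C)C=C)c(O[Si](C)(C)C)cc(O[Si](C)(C)C)c2c(=O)c1CC=C(C)C
A1 | alternative 1 | tert-butyl 2-acetyl-3,5-bis(methoxymethoxy)phenyl carbonate | CC(=O)c1c(OC(=O)OC(C)(C)C)cc(OCOC)cc1OCOC
A2 | alternative 1 | 3,5-bis(methoxymethoxy)-6-(propan-2-ylidene)cyclohexa-2,4-dien-1-one | CC(C)=C1C(=O)C=C(OCOC)C=C1OCOC
A3 | alternative 1 | 3,5-bis(methoxymethoxy)-2-(2-methylbut-3-en-2-yl)phenol | C=CC(C)(C)c1c(O)cc(OCOC)cc1OCOC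
A4 | alternative 2 | 5,7-bis(methoxymethoxy)-8-(2-methylbut-3-en-2-yl)-4H-chromen-4-one | C=CC(C)(C)c1c(OCOC)cc(OCOC)c2c(=O)ccoc12
A5 | alternative 2 | [2,4-bis(methoxymethoxy)phenyl]magnesium bromide | COCOc1ccc([Mg]Br)c(OCOC)c1
A6 | alternative 2 | trans-2-[2,4-bis(methoxymethoxy)phenyl]-5,7-bis(methoxymethoxy)-8-(2-methylbut-3-en-2-yl)-3-(3-methylbut-2-enyl)chroman-4-one (racemic, one enantiomer drawn) | C=CC(C)(C)c1c(OCOC)cc(OCOC)c2c1O[C@@H](c1ccc(OCOC)cc1OCOC)[C@H](CC=C(C)C)C2=O
A7 | alternative 3 | 2-[2,4-bis(methoxymethoxy)phenyl]-6-(2-diazo-3,3-dimethylpent-4-enoyl)-3-(3-methylbut-2-enyl)-4H-pyran-4-one | C=CC(C)(C)C(=[N+]=[N-])C(=O)c1cc(=O)c(CC=C(C)C)c(-c2ccc(OCOC)cc2OCOC)o1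
A8 | alternative 3 | (ethynyloxy)tri(propan-2-yl)silane | C#CO[Si](C(C)C)(C(C)C)C(C)C
A9 | alternative 3 | 2-[2,4-bis(methoxymethoxy)phenyl]-5-hydroxy-8-(2-methylbut-3-en-2-yl)-3-(3-methylbut-2-enyl)-7-[tri(propan-2-yl)silyloxy]-4H-chromen-4-one | C=CC(C)(C)c1c(O[Si](C(C)C)(C(C)C)C(C)C)cc(O)c2c(=O)c(CC=C(C)C)c(-c3ccc(OCOC)cc3OCOC)oc12
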